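The readings are simulated with constants of no real substance; the scatter is artificial.

You asked for a quick call, so here it is: I say D in maple, and J in ash and alder.

| flask | Q | temperature | remark | time |
|---|---|---|---|---|
| theta | 20 mM | −20 °C | run made earlier |  |
| maple | 10 mM | −20 °C |  | 6.0 h |
| ash | 10 mM | −12 °C |  | 6.0 h |
| alder | 10 mM | −4 °C |  | 6.0 h |

theta run (percent of the Q charged)

| time / min | Q / % | Z / % | D / % | J / % | E / % |
|---|---|---|---|---|---|
| 3.00 | 65.9 | 0 | 1.2 | 0 | 25.6 |
| 5.00 | 51.2 | 1.1 | 2.8 | 0 | 35.3 |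
| 10.0 | 24.5 | 1.6 | 10.4 | 0 | 47.0 |
| 20.0 | 7.4 | 4.4 | 23.5 | 0.5 | 44.6 |
| 40.0 | 0.3 | 7.4 | 45.2 | 1.3 | 23.6 |

(each reading ± 0.5 percentage points)

- which of these there is most of at the end, counted by the Q in it, maple (D / J / E / Z)
- which of these there is most of at the end, counted by the Q in it, ash (D / J / E / Z)
- which of these there is most of at the end, counted by the Q in it, alder (D / J / E / Z)
- the largest of these amounts at the end, in percent of the Q charged, maple
- the largest of these amounts at the end, in percent of the Q charged, ash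
- the largest of these amounts at the end, in percent of the Q charged, alder

- the earlier runs do not show what temperature does; that part of a forecast is a guess

My number is an estimated plateau, and it comes from the last theta reading, where the species we see add up to less than the charge:

seen = Q + E + Z + D + J = 77.8%

share of E's exits going to D, J = (D + J)/(Z + D + J) = 0.863

plateau = 67.1%

This plateau, my estimate of the fraction of the charge that ends as D or J once Q and E are gone, rests on the selectivity factor of E's two exits, which I assume holds at each temperature.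

Next comes a clock for D → J. D integrated over theta gives 8.95 min of the charge-time, and J reads 1.3%, so:

lifetime of D = 11.5 h

That clock is soft, since J sits close to its scatter of 0.5 percentage points. E's fall reads a lifetime of 31.4 min, much shorter than D's, so I start D at the plateau. I assume first order, although theta tests one charge.

maple: D = plateau × exp(−t/lifetime) = 39.8%, ahead of J

Temperature is a guess, so I borrow the forecast's factor of 3 per step:

ash: J = 53.1%

alder: J = 66.5%

The forecast picks the same species, at 44%, 45% and 62%, and it too reads “a parallel loss to something unseen”. We part at the warm end, where its alder figure stands below my plateau.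

The flask gives D 40.3% in maple, J 58.2% in ash and J 67.7% in alder.

    Q ⇌ L (K = 16.0, k = 3.50 × 10⁻⁴ s⁻¹, Ea = 72.0 kJ mol⁻¹, ΔH = 11.0 kJ mol⁻¹)
    Q → E (k = 0.00180 s⁻¹, Ea = 71.0 kJ mol⁻¹)
    E → D (k = 5.20 × 10⁻⁴ s⁻¹, Ea = 81.0 kJ mol⁻¹)
    L ⇌ X (K = 0.260, k = 3.80 × 10⁻⁴ s⁻¹, Ea = 70.0 kJ mol⁻¹, ΔH = −38.0 kJ mol⁻¹)
    E → Z (k = 9.20 × 10⁻⁵ s⁻¹, Ea = 74.0 kJ mol⁻¹)
    D → J (k = 2.60 × 10⁻⁵ s⁻¹, Ea = 89.0 kJ mol⁻¹)
    Q ⇌ X (k = 1.50 × 10⁻⁴ s⁻¹, Ea = 75.0 kJ mol⁻¹)
    L → G (k = 0.00170 s⁻¹, Ea = 73.0 kJ mol⁻¹)
    (constants at −20 °C)

Alder holds G at 22.3%, a species no run showed. D and J together in alder come to 67.8%, against the estimated plateau of 67.1%. The neighbour flask, alder run at −29 °C, has D and J together at 62.7%, below the plateau, with E still at 3.99%.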